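**Retrosynthetic overview**

- The route rests on one feature: in ring A the bromines at C3 and C5 lie ortho and para to the aryloxy oxygen on C2 but meta to the oxygen on C1. A methoxy group at C1 would send bromine to C4 and C6, so C1 carries a formyl group (a meta director) during bromination.
- Disconnections, in retrosynthetic order: O–CH3 (Williamson); C1–O back to C1–CHO (Baeyer–Villiger, then formate cleavage); C3–Br and C5–Br (electrophilic bromination of the formyl diaryl ether); C2–O diaryl ether bond (SNAr of 2,4-dibromophenol on 2-fluorobenzaldehyde).
- No ring is formed; both benzene rings are bought, and ring B already carries its two bromines. The target is achiral.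

Key step: step 2

**Route**

Step 1
Reactants: 1 2-fluorobenzaldehyde; 2 2,4-dibromophenol
Product: 3 2-(2,4-dibromophenoxy)benzaldehyde
Conditions: K2CO3 (1.5 equiv), N,N-dimethylacetamide, 140 °C, N2
Reagents that add atoms: none
Why: Nucleophilic aromatic substitution by addition–elimination, in which the ortho formyl group stabilises the anionic adduct and fluoride is the best leaving group, while the unactivated C–Br bonds of the phenoxide are not touched.

Step 2
Reactants: 3 2-(2,4-dibromophenoxy)benzaldehyde; 4 bromine
Product: 6 3,5-dibromo-2-(2,4-dibromophenoxy)benzaldehyde, via 5-bromo-2-(2,4-dibromophenoxy)benzaldehyde 5 (not isolated)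
Conditions: Br2 (2.1 equiv), FeBr3 (10 mol%), 1,2-dichloroethane, 0 °C to 60 °C, dark
Reagents that add atoms: bromine (4), BrBr
Why: Electrophilic aromatic substitution: bromine polarised by FeBr3 attacks ring A to give an arenium ion that loses a proton, first at C5 (para to the ether oxygen, giving 5) and then at C3 (ortho to the same oxygen). The closest known reaction type is the ring bromination of 2-alkoxy- and 2-hydroxybenzaldehydes, which enters the two positions meta to the formyl group. No ring is closed and no stereocentre is formed. The step needs positional selectivity within ring A and preference for ring A over ring B: in both arenium ions the charge rests on C2, C4 and C6 and is taken up by the ether oxygen, never on the formyl-bearing C1, so the meta-directing formyl group and the ortho/para-directing aryloxy group point to the same two carbons. Ring B offers only C6', which is meta to two bromines and crowded by the ether link, so it should react more slowly than C3 of ring A; FeBr3 is kept catalytic so that the carbonyl is not held as a strongly deactivating Lewis acid complex, bromine is held near two equivalents, and light is excluded to avoid radical attack on the formyl C–H.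

Step 3
Reactants: 6 3,5-dibromo-2-(2,4-dibromophenoxy)benzaldehyde; 7 3-chloroperbenzoic acid (mCPBA)
Product: 9 3,5-dibromo-2-(2,4-dibromophenoxy)phenol, via 3,5-dibromo-2-(2,4-dibromophenoxy)phenyl formate 8 (not isolated)
Conditions: mCPBA (1.5 equiv), CH2Cl2, reflux; aq. Na2SO3 wash, solvent exchange; then HCl (cat.), MeOH, rt
Reagents that add atoms: 3-chloroperbenzoic acid (7), OOC(=O)c1cccc(Cl)c1
Why: Baeyer–Villiger oxidation of an aryl aldehyde (Dakin-type), in which the peracid adduct rearranges with migration of the aryl group, helped by the ortho aryloxy oxygen, to the aryl formate, which acid-catalysed transesterification with methanol then cleaves to the phenol and volatile methyl formate, while the aryl bromides and the diaryl ether are inert to both reagents.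

Step 4
Reactants: 9 3,5-dibromo-2-(2,4-dibromophenoxy)phenol; 10 iodomethane
Product: 11 1,5-dibromo-2-(2,4-dibromophenoxy)-3-methoxybenzene (target)
Conditions: MeI (1.5 equiv), K2CO3 (2 equiv), acetone, reflux
Reagents that add atoms: iodomethane (10), CI
Why: Williamson ether synthesis, in which the acidic dibromophenol is deprotonated by K2CO3 and the phenoxide is methylated by SN2 attack on iodomethane, with no other nucleophilic site in the molecule.

**Compound list**

1 | 2-fluorobenzaldehyde | O=Cc1ccccc1F | starting material
2 | 2,4-dibromophenol | Oc1ccc(Br)cc1Br | starting material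
3 | 2-(2,4-dibromophenoxy)benzaldehyde | O=Cc1ccccc1Oc1ccc(Br)cc1Br | intermediate
4 | bromine | BrBr | starting material
5 | 5-bromo-2-(2,4-dibromophenoxy)benzaldehyde | O=Cc1cc(Br)ccc1Oc1ccc(Br)cc1Br | intermediate
6 | 3,5-dibromo-2-(2,4-dibromophenoxy)benzaldehyde | O=Cc1cc(Br)cc(Br)c1Oc1ccc(Br)cc1Br | intermediate
7 | 3-chloroperbenzoic acid (mCPBA) | OOC(=O)c1cccc(Cl)c1 | starting material
8 | 3,5-dibromo-2-(2,4-dibromophenoxy)phenyl formate | O=COc1cc(Br)cc(Br)c1Oc1ccc(Br)cc1Br | intermediate
9 | 3,5-dibromo-2-(2,4-dibromophenoxy)phenol | Oc1cc(Br)cc(Br)c1Oc1ccc(Br)cc1Br | intermediate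
10 | iodomethane | CI | starting material
11 | 1,5-dibromo-2-(2,4-dibromophenoxy)-3-methoxybenzene | COc1cc(Br)cc(Br)c1Oc1ccc(Br)cc1Br | target

**Step count**

Total step count: 4. Longest linear sequence: 4 steps (from 1 or 2 to 11).

**Steps most likely to fail**

Step 2. The second bromination may lose ring selectivity. Once C5 is brominated, C3 of ring A and C6' of ring B are deactivated to a similar degree, so bromine may enter ring B, or the reaction may stall after one bromine. The fallback brominates before the ether is made, so that no second ring competes. It sets out from 1: NBS (2.2 equiv) in concentrated H2SO4 at 60 °C should give 3,5-dibromo-2-fluorobenzaldehyde F1, since fluorine (ortho/para) and formyl (meta) both direct to C3 and C5. SNAr of 2 on F1 (K2CO3, N,N-dimethylacetamide, 120 °C) displaces the fluoride, which is activated by the ortho formyl group, and comes back to the route at 6.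

Step 3. In the peracid adduct, hydride may migrate in place of the electron-poor aryl group, leading to the benzoic acid and not the formate. The fallback replaces the migrating hydrogen by a methyl group, which migrates poorly. It sets out from 6: MeMgBr (THF, −78 °C) should give racemic 1-[3,5-dibromo-2-(2,4-dibromophenoxy)phenyl]ethanol F2, and Dess–Martin periodinane (CH2Cl2, rt) then gives 1-[3,5-dibromo-2-(2,4-dibromophenoxy)phenyl]ethanone F3. Baeyer–Villiger oxidation of this aryl methyl ketone with trifluoroperacetic acid (trifluoroacetic anhydride, urea–H2O2, CH2Cl2, 0 °C to rt) should give 3,5-dibromo-2-(2,4-dibromophenoxy)phenyl acetate F4 by aryl migration. Methanolysis (K2CO3 cat., MeOH, rt) comes back to the route at 9.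

Step 1. The hindered, weakly nucleophilic dibromophenoxide may substitute slowly, so that at the temperature needed the aldehyde is lost to base-induced disproportionation or to attack by amine from solvent breakdown. The fallback uses a nitrile as a more robust activating group. It sets out from 2: SNAr on 2-fluorobenzonitrile (K2CO3, dimethyl sulfoxide, 100 °C) should give 2-(2,4-dibromophenoxy)benzonitrile F5. Partial reduction with i-Bu2AlH (toluene, −78 °C), followed by aqueous HCl hydrolysis of the aldimine, comes back to the route at 3.

**Further compounds**

F1 | step 2 | 3,5-dibromo-2-fluorobenzaldehyde | O=Cc1cc(Br)cc(Br)c1F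
F2 | step 3 | racemic 1-[3,5-dibromo-2-(2,4-dibromophenoxy)phenyl]ethanol | CC(O)c1cc(Br)cc(Br)c1Oc1ccc(Br)cc1Br
F3 | step 3 | 1-[3,5-dibromo-2-(2,4-dibromophenoxy)phenyl]ethanone | CC(=O)c1cc(Br)cc(Br)c1Oc1ccc(Br)cc1Br
F4 | step 3 | 3,5-dibromo-2-(2,4-dibromophenoxy)phenyl acetate | CC(=O)Oc1cc(Br)cc(Br)c1Oc1ccc(Br)cc1Br
F5 | step 1 | 2-(2,4-dibromophenoxy)benzonitrile | N#Cc1ccccc1Oc1ccc(Br)cc1Br
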